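**Retrosynthetic overview**
- CJ-13,108 has one ring to build, the γ-lactone. It is closed last, by attack of the C3 alkoxide on an ortho methyl ester; the benzene ring is bought.
- Key disconnection: C3–C3a (carbinol carbon to arene). The former aldehyde carbon of the C15 chain is used as an α-acetoxyalkyl anion equivalent, made reductively at nickel from a racemic 1-chloroalkyl acetate, and joined to an aryl bromide carbon. Both carbons are electrophilic in normal polarity. A chiral nickel catalyst makes the coupling enantioconvergent, so (S)-C3 is set in the bond-forming step.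
- Chain: the 1-chloroalkyl acetate comes from a keto-aldehyde and acetyl chloride; the keto-aldehyde comes from an ω-bromo alcohol and acetoacetate (alkylation, decarboxylation, oxidation). The methyl ketone is carried unprotected.
- Arene: the ortho-bromo benzoate ester comes from 1-bromo-3,5-dimethoxybenzene by formylation and oxidative esterification.
- Ring order: arene (purchased), then the lactone, in the same flask as the key coupling.

The ligand enantiomer that gives (S)-C3 in step 6 is not assigned in advance; the sense is checked on the first run (chiral HPLC, optical rotation).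

**Step 1**
Reactants: 1 1-bromo-3,5-dimethoxybenzene
Product: 3 2-bromo-4,6-dimethoxybenzaldehyde, via iminium salt 2 (not isolated)
Conditions: POCl3, DMF, 0 to 95 °C; then aq. NaOAc
Reagents that add atoms: N,N-dimethylformamide CN(C)C=O; water O
Why: Vilsmeier–Haack formylation, in which the chloroiminium ion attacks the ring carbon para to one methoxy group and ortho to the other (the position next to bromine), the main site for this substrate, and aqueous work-up hydrolyses iminium salt 2 to the aldehyde; the minor 4-bromo-2,6-dimethoxy isomer is removed by crystallisation.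

**Step 2**
Reactants: 3 2-bromo-4,6-dimethoxybenzaldehyde
Product: 4 methyl 2-bromo-4,6-dimethoxybenzoate
Conditions: I2, KOH, MeOH, 0 °C to rt
Reagents that add atoms: methanol CO
Why: Oxidative esterification, in which the methyl hemiacetal of the aldehyde is oxidised by hypoiodite to the methyl ester under conditions that leave the aryl bromide and the ring untouched.

**Step 3**
Reactants: 5 12-bromododecan-1-ol; 6 ethyl acetoacetate
Product: 9 15-hydroxypentadecan-2-one, via alkylated keto ester 7 (not isolated), via beta-keto acid 8 (not isolated)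
Conditions: K2CO3, KI (cat.), acetone, reflux; then 10% aq. H2SO4, 1,4-dioxane, reflux
Reagents that add atoms: none
Why: Acetoacetic ester ketone synthesis, in which the carbonate-generated enolate of 6 is C-alkylated by the primary bromide (free hydroxyl tolerated) and dilute acid hydrolyses ester 7 to β-keto acid 8, which loses CO2 to give the methyl ketone.

**Step 4**
Reactants: 9 15-hydroxypentadecan-2-one
Product: 10 14-oxopentadecanal
Conditions: TEMPO (10 mol%), PhI(OAc)2 (1.1 equiv), CH2Cl2, rt
Reagents that add atoms: none
Why: TEMPO-catalysed oxoammonium oxidation with PhI(OAc)2 as terminal oxidant converts the primary alcohol to the aldehyde without over-oxidation and does not touch the ketone.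

**Step 5**
Reactants: 10 14-oxopentadecanal
Product: 11 rac-1-chloro-14-oxopentadecyl acetate (used crude)
Conditions: AcCl (1.3 equiv), ZnCl2 (2 mol%), CH2Cl2, −10 °C to rt; evaporate
Reagents that add atoms: acetyl chloride CC(Cl)=O
Why: Lewis-acid-catalysed addition of an acyl chloride across an aldehyde C=O (1-chloroalkyl ester formation) is fast for aldehydes and not for ketones, so only C1 reacts, and the new centre is deliberately formed racemic because step 6 is enantioconvergent.

**Step 6**
Reactants: 11 rac-1-chloro-14-oxopentadecyl acetate; 4 methyl 2-bromo-4,6-dimethoxybenzoate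
Product: 14 (3S)-5,7-dimethoxy-3-(13-oxotetradecyl)-2-benzofuran-1(3H)-one (CJ-13,108), via benzylic acetate 12 (not isolated), via hydroxy ester 13 (not isolated)
Conditions: NiBr2·diglyme (10 mol%), C2-symmetric 4,4'-di(heptan-4-yl)-4,4',5,5'-tetrahydro-2,2'-bioxazole (12 mol%, enantiomer giving the (S) product), Mn powder (3 equiv), TMSCl (0.4 equiv), NaI (0.5 equiv), 1,4-dioxane/DMA 4:1, 10 °C; then K2CO3, MeOH, rt
Reagents that add atoms: none
Why: Proposed new method: zerovalent nickel bearing the chiral bioxazoline inserts into the ester-activated C–Br bond of 4 while chlorine abstraction from racemic 11 by monovalent nickel gives a planar α-acetoxyalkyl radical (the former aldehyde carbon, now an α-oxy carbanion equivalent), whose ligand-controlled capture by the aryl–nickel species and reductive elimination from trivalent nickel form the C3–aryl bond enantioconvergently and set the (S) centre, after which carbonate-catalysed methanolysis of acetate 12 lets the alkoxide of 13 close the lactone on the neighbouring ester without touching C3; the closest known reaction types are nickel-catalysed enantioconvergent couplings of racemic 1-haloalkyl esters with organozinc reagents and asymmetric nickel-catalysed aryl–alkyl cross-electrophile couplings of secondary alkyl chlorides under manganese reduction.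

**Compound list**
1 | 1-bromo-3,5-dimethoxybenzene | COc1cc(Br)cc(OC)c1 | starting material
2 | N-[(2-bromo-4,6-dimethoxyphenyl)methylidene]-N-methylmethanaminium dichlorophosphate | C[N+](C)=Cc1c(Br)cc(OC)cc1OC.[O-]P(Cl)(Cl)=O | intermediate
3 | 2-bromo-4,6-dimethoxybenzaldehyde | O=Cc1c(Br)cc(OC)cc1OC | intermediate
4 | methyl 2-bromo-4,6-dimethoxybenzoate | COC(=O)c1c(Br)cc(OC)cc1OC | intermediate
5 | 12-bromododecan-1-ol | OCCCCCCCCCCCCBr | starting material
6 | ethyl acetoacetate (ethyl 3-oxobutanoate) | CCOC(=O)CC(C)=O | starting material
7 | ethyl 2-acetyl-14-hydroxytetradecanoate (racemic) | CCOC(=O)C(CCCCCCCCCCCCO)C(C)=O | intermediate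
8 | 2-acetyl-14-hydroxytetradecanoic acid (racemic) | OC(=O)C(CCCCCCCCCCCCO)C(C)=O | intermediate
9 | 15-hydroxypentadecan-2-one | CC(=O)CCCCCCCCCCCCCO | intermediate
10 | 14-oxopentadecanal | CC(=O)CCCCCCCCCCCCC=O | intermediate
11 | rac-1-chloro-14-oxopentadecyl acetate | CC(=O)CCCCCCCCCCCCC(Cl)OC(C)=O | intermediate
12 | methyl 2-[(1S)-1-acetoxy-14-oxopentadecyl]-4,6-dimethoxybenzoate | COC(=O)c1c(OC)cc(OC)cc1[C@H](CCCCCCCCCCCCC(C)=O)OC(C)=O | intermediate
13 | methyl 2-[(1S)-1-hydroxy-14-oxopentadecyl]-4,6-dimethoxybenzoate | COC(=O)c1c(OC)cc(OC)cc1[C@H](CCCCCCCCCCCCC(C)=O)O | intermediate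
14 | (3S)-5,7-dimethoxy-3-(13-oxotetradecyl)-2-benzofuran-1(3H)-one (CJ-13,108) | COc1cc(OC)c2c(c1)[C@H](CCCCCCCCCCCCC(C)=O)OC2=O | target

**Step count and risk**
Total steps: 6. Longest linear sequence: 4 (steps 3, 4, 5, 6, from 5 and 6). The arene branch (steps 1, 2) joins at step 6.

Most likely to fail, in order:

Step 6. The enantioconvergent coupling is unproven: cross-selectivity against biaryl and alkyl dimer, and the level of ee, are open. The fallback sets out from aldehyde 10 and aryl bromide 4 (11 is skipped) and makes the same C3–aryl bond at the ketone oxidation level. A photoredox/nickel/hydrogen-atom-transfer acylation (Ir[dF(CF3)ppy]2(dtbbpy)PF6, NiBr2·glyme, 4,4'-di-tert-butyl-2,2'-bipyridine, quinuclidine, K2CO3, dioxane, blue LEDs) uses the aldehyde C–H of 10 as an acyl anion equivalent and gives methyl 2,4-dimethoxy-6-(14-oxopentadecanoyl)benzoate F1. Noyori–Ikariya transfer hydrogenation (RuCl(p-cymene)[(S,S)-TsDPEN], HCO2H/Et3N 5:2, 30 °C) reduces the aryl ketone in preference to the dialkyl ketone and gives the (S)-alcohol. That alcohol is 13, where the route is rejoined, and it closes to 14.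

Step 5. Chloro acetate 11 is moisture-sensitive and the ZnCl2/AcCl medium may attack the methyl ketone. The fallback sets out from 10. Ac2O with FeCl3 (cat.) gives the stable, chromatographable acylal 14-oxopentadecane-1,1-diyl diacetate F2, selectively at the aldehyde. Me3SiBr (ZnBr2 cat., CH2Cl2, 0 °C) then exchanges one acetate for bromide to give rac-1-bromo-14-oxopentadecyl acetate F3. F3 takes the place of 11 in step 6, and the route is rejoined at 12.

Step 1. Regioselectivity of the formylation and removal of the isomer may cost material. The fallback leaves the carboxyl carbon to the end and sets out from 1 and 11. The nickel coupling of step 6, run with 1 itself, gives (1S)-1-(3,5-dimethoxyphenyl)-14-oxopentadecyl acetate F4. NBS (MeCN, 0 °C) brominates ortho to the side chain and para to a methoxy group to give (1S)-1-(2-bromo-3,5-dimethoxyphenyl)-14-oxopentadecyl acetate F5. Pd(OAc)2/Xantphos, CO (1 atm), K2CO3, MeOH, 70 °C first removes the acetate to give (15S)-15-(2-bromo-3,5-dimethoxyphenyl)-15-hydroxypentadecan-2-one F6 and then closes the lactone by carbonylation. The route is rejoined at 14.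

**Further compounds**
F1 | step 6 | methyl 2,4-dimethoxy-6-(14-oxopentadecanoyl)benzoate | COC(=O)c1c(OC)cc(OC)cc1C(=O)CCCCCCCCCCCCC(C)=O
F2 | step 5 | 14-oxopentadecane-1,1-diyl diacetate | CC(=O)CCCCCCCCCCCCC(OC(C)=O)OC(C)=O
F3 | step 5 | rac-1-bromo-14-oxopentadecyl acetate | CC(=O)CCCCCCCCCCCCC(Br)OC(C)=O
F4 | step 1 | (1S)-1-(3,5-dimethoxyphenyl)-14-oxopentadecyl acetate | COc1cc(OC)cc(c1)[C@H](CCCCCCCCCCCCC(C)=O)OC(C)=O
F5 | step 1 | (1S)-1-(2-bromo-3,5-dimethoxyphenyl)-14-oxopentadecyl acetate | COc1cc(OC)c(Br)c(c1)[C@H](CCCCCCCCCCCCC(C)=O)OC(C)=O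
F6 | step 1 | (15S)-15-(2-bromo-3,5-dimethoxyphenyl)-15-hydroxypentadecan-2-one | COc1cc(OC)c(Br)c(c1)[C@H](CCCCCCCCCCCCC(C)=O)O
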